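The south-east run is the one we measure from, and from it we want the product that green and red hold after 3.0 min.

| flask | substrate | partner | precatalyst | remark | time |
|---|---|---|---|---|---|
| north-east | 2 M | 2.6 M | 0.23 mM | run made earlier |  |
| east | 2 M | 2.6 M | 0.53 mM | run made earlier |  |
| south | 2 M | 2.6 M | 0.95 mM | run made earlier |  |
| south-east | 0.90 M | 2.6 M | 1 mM | run made earlier |  |
| green | 0.50 M | 2.60 M | 0.30 mM |  | 3.0 min |
| red | 2.0 M | 2.60 M | 1.0 mM |  | 3.0 min |

| north-east: time / s | north-east: product / % | east: time / s | east: product / % | south: time / s | south: product / % | south-east: time / s | south-east: product / % |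
|---|---|---|---|---|---|---|---|
| 25.0 | 1.1 | 25.0 | 3.4 | 25.0 | 8.5 | 10.0 | 0.9 |
| 50.0 | 2.1 | 50.0 | 9.6 | 50.0 | 20.7 | 20.0 | 5.3 |
| 80.0 | 5.1 | 80.0 | 17.9 | 80.0 | 36.0 | 40.0 | 17.1 |
| 90.0 | 7.8 | 90.0 | 21.5 | 90.0 | 39.8 | 60.0 | 27.7 |
| 120 | 10.9 | 120 | 29.7 | 120 | 50.0 | 120 | 55.2 |

(each reading ± 0.5 percentage points)

- which of the two ends with the higher amount of product, in percent of the substrate charged ("neither" if they lie within 2 percentage points) (green / red / neither)
- product at the end, in percent of the substrate charged, green
- product at the end, in percent of the substrate charged, red

First instants: south-east shows just 0.9 % product at 10.0 s, so the run starts with a lag. Middle: from east to south the precatalyst charge grows by a factor 1.79 and the reading at 120 s by 1.68, so we take the rate as proportional to precatalyst charge c. We also take it as proportional to substrate and partner. The partner order is an assumption, since these runs share 2.6 M of partner. With charges a of substrate and b of partner, and y the fraction of substrate turned into product, this rate integrates in closed form: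

g(y) = ln[(1 − y·a/b)/(1 − y)] = (b − a)·k·c·(t − lag)

South-east gives g = 0.127 at 40.0 s and 0.591 at 120 s. The slope between them gives

k = 3.41 M⁻² s⁻¹, lag = 18.2 s

This k is our turnover constant, read from readings with their scatter. We carry this lag over to green and red as well, which is a further assumption.

End: inverting with E = exp[(b − a)·k·c·(t − lag)] gives y = (E − 1)/(E − a/b).

Green: E = 1.42, y = 34.0 %

Red: E = 1.39, y = 63.0 %

By this reckoning partner falls to 93.5 % of its charge in green, which is nearly pseudo-first-order, but to 51.5 % in red, so red needs the full form. We expect red to end higher.

The forecast, reckoned separately, says red, with 31 % for green and 65 % for red, and calls its partner dependence tentative in the words “though that order is tentative”. Its figures differ from ours, lower for green and higher for red.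

The flasks give 26.3 % in green and 67.8 % in red, so red ends higher by 41 percentage points, far more than the gaps of 4.7 points and 2.8 points between forecast and flask. Green also holds 8.99 % as intermediate at 3.00 min, and our 34.0 % from k lies closer to its 35.3 % of substrate converted than to its product.

    substrate + catalyst ⇌ catalyst + intermediate (K = 1.40, k = 8.80 M⁻¹ s⁻¹)
    partner + catalyst + intermediate → catalyst + product (k = 25.0 M⁻² s⁻¹)
    precatalyst → catalyst (k = 0.450 s⁻¹)

Green read at 8.0 min: k gives E = 2.70 and y = 67.8 %. The computed flask holds 63.1 % product, 4.99 % intermediate and 31.9 % substrate left.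

(The earlier runs and the new flask were generated by integration with constants of no real substance, and the scatter is random.)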